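**Retrosynthetic overview**
1. Target 17 ⇐ one hydrogenation/hydrogenolysis of tetrabenzyl dienone 16, which saturates two C=C bonds and removes four O-benzyl groups.
2. 16 ⇐ dehydration, through acetate 15, of β-hydroxy ketone 14. The key C2–C3 bond comes from a directed aldol addition of the lithium enolate of ketone 11 to the C9 aldehyde 9.
3. 9 ⇐ oxidation of alcohol 8 ⇐ Wittig olefination of 2-(benzyloxy)benzaldehyde 2 with the C8 ylide made from octane-1,8-diol 3.
4. 11 ⇐ tri-O-benzylation of 2,4,6-trihydroxyacetophenone 10; 2 ⇐ O-benzylation of salicylaldehyde 1.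
5. No ring is formed. Both benzene rings are bought intact in 1 and 10.

Assumption: the SMILES holds no stereocentre and no C=C bond, so the target is achiral and needs no asymmetric step; the one transient stereocentre (C3 of 13–15) is made racemic and erased in step 9.

**Step 1**
Reactants: 1 salicylaldehyde (2-hydroxybenzaldehyde)
Product: 2 2-(benzyloxy)benzaldehyde
Conditions: BnBr (1.1 equiv), K2CO3 (1.5 equiv), DMF, rt → 50 °C
Reagents that add atoms: benzyl bromide, BrCc1ccccc1
Why: Williamson ether synthesis, in which the acidic phenol is ionised by carbonate and displaces bromide from a very reactive benzylic halide while the non-enolisable aldehyde is inert.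

**Step 2**
Reactants: 3 octane-1,8-diol
Product: 4 8-bromooctan-1-ol
Conditions: 48% aq HBr (1.2 equiv), toluene, reflux, 20 h
Reagents that add atoms: hydrogen bromide, Br
Why: SN2 monobromination of a symmetrical diol in a two-phase system, where the bromo alcohol moves into the toluene layer away from the acid, so the dibromide stays minor and is removed by chromatography.

**Step 3**
Reactants: 4 8-bromooctan-1-ol
Product: 5 (8-hydroxyoctyl)triphenylphosphonium bromide
Conditions: PPh3 (1.05 equiv), MeCN, reflux, 36 h; dried azeotropically with toluene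
Reagents that add atoms: triphenylphosphine, c1ccc(cc1)P(c1ccccc1)c1ccccc1
Why: SN2 quaternisation of triphenylphosphine by an unhindered primary bromide, which the free hydroxyl does not disturb.

**Step 4**
Reactants: 5 (8-hydroxyoctyl)triphenylphosphonium bromide; 2 2-(benzyloxy)benzaldehyde
Product: 8 (Z)-9-[2-(benzyloxy)phenyl]non-8-en-1-ol, via alkoxide ylide 6 (not isolated), via sodium alkoxide 7 (not isolated)
Conditions: NaHMDS (2.1 equiv, 1.0 M in THF), THF, −78 → 0 °C, 1 h; then 2 (0.95 equiv), −78 °C → rt; H2O quench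
Reagents that add atoms: none
Why: Wittig olefination, in which two equivalents of base give the alkoxide ylide and this non-stabilised ylide adds to the non-enolisable aromatic aldehyde under lithium-free conditions to give mainly the Z alkene (the minor E isomer is carried along harmlessly because this C=C is hydrogenated in step 10).

**Step 5**
Reactants: 8 (Z)-9-[2-(benzyloxy)phenyl]non-8-en-1-ol
Product: 9 (Z)-9-[2-(benzyloxy)phenyl]non-8-enal
Conditions: Dess–Martin periodinane (1.2 equiv), CH2Cl2, 0 °C → rt, 1.5 h; used promptly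
Reagents that add atoms: none
Why: Dess–Martin oxidation takes the primary alcohol to the aldehyde under near-neutral conditions without over-oxidation and leaves the benzyl ether and the styrene C=C alone.

**Step 6**
Reactants: 10 2,4,6-trihydroxyacetophenone (commercial monohydrate, dried)
Product: 11 1-[2,4,6-tris(benzyloxy)phenyl]ethan-1-one
Conditions: BnBr (3.6 equiv), K2CO3 (5 equiv), DMF, 80 °C, 12 h
Reagents that add atoms: benzyl bromide, BrCc1ccccc1
Why: Threefold Williamson ether synthesis, since in hot DMF with excess carbonate even the two phenols hydrogen-bonded to the acetyl group are ionised and O-benzylated while carbonate is too weak to enolise the methyl ketone.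

**Step 7 (key step)**
Reactants: 11 1-[2,4,6-tris(benzyloxy)phenyl]ethan-1-one (1.1 equiv); 9 (Z)-9-[2-(benzyloxy)phenyl]non-8-enal (1.0 equiv)
Product: 14 rac-(10Z)-11-[2-(benzyloxy)phenyl]-3-hydroxy-1-[2,4,6-tris(benzyloxy)phenyl]undec-10-en-1-one, via lithium enolate 12 (not isolated), via lithium aldolate 13 (not isolated)
Conditions: LDA (1.05 equiv, commercial 2.0 M solution), THF, −78 °C, 45 min; then 9 in THF, −78 °C, 1 h; AcOH (1.2 equiv) in THF at −78 °C
Reagents that add atoms: none
Why: Directed (crossed) aldol addition, in which the ketone has a single enolisable site and is deprotonated fully and irreversibly before the aldehyde is added, the lithium enolate adds to the unhindered aldehyde at −78 °C faster than it exchanges protons, the cold acid quench blocks retro-aldol, and the new C3 carbinol centre forms as a racemate that is erased in step 9.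

**Step 8**
Reactants: 14 rac-(10Z)-11-[2-(benzyloxy)phenyl]-3-hydroxy-1-[2,4,6-tris(benzyloxy)phenyl]undec-10-en-1-one
Product: 15 rac-(10Z)-11-[2-(benzyloxy)phenyl]-1-oxo-1-[2,4,6-tris(benzyloxy)phenyl]undec-10-en-3-yl acetate
Conditions: Ac2O (2 equiv), pyridine (3 equiv), DMAP (5 mol %), CH2Cl2, 0 °C → rt
Reagents that add atoms: acetic anhydride, CC(=O)OC(C)=O
Why: DMAP-catalysed O-acylation turns the secondary hydroxyl into a leaving group under conditions too weakly basic for retro-aldol cleavage, and the racemic stereocentre is not touched.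

**Step 9**
Reactants: 15 rac-(10Z)-11-[2-(benzyloxy)phenyl]-1-oxo-1-[2,4,6-tris(benzyloxy)phenyl]undec-10-en-3-yl acetate
Product: 16 (2E,10Z)-11-[2-(benzyloxy)phenyl]-1-[2,4,6-tris(benzyloxy)phenyl]undeca-2,10-dien-1-one
Conditions: DBU (1.5 equiv), CH2Cl2, 0 °C → rt, 2 h
Reagents that add atoms: none
Why: E1cB β-elimination, in which DBU removes the acidic C2–H next to the ketone and acetate leaves, giving the conjugated E-enone and erasing the C3 stereocentre.

**Step 10**
Reactants: 16 (2E,10Z)-11-[2-(benzyloxy)phenyl]-1-[2,4,6-tris(benzyloxy)phenyl]undeca-2,10-dien-1-one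
Product: 17 11-(2-hydroxyphenyl)-1-(2,4,6-trihydroxyphenyl)undecan-1-one
Conditions: H2 (1 atm), 10% Pd/C, EtOAc/MeOH 1:1, rt, 12 h
Reagents that add atoms: none
Why: Catalytic hydrogenation with hydrogenolysis, in which Pd/C first saturates the enone and styrene C=C bonds and then cleaves the four aryl benzyl ethers, the electron-rich and strongly hydrogen-bonded acylphloroglucinol ketone is not reduced at 1 atm, and the product has no stereocentre.

**Compound list**
1 | salicylaldehyde | O=Cc1ccccc1O | starting material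
2 | 2-(benzyloxy)benzaldehyde | O=Cc1ccccc1OCc1ccccc1 | intermediate
3 | octane-1,8-diol | OCCCCCCCCO | starting material
4 | 8-bromooctan-1-ol | OCCCCCCCCBr | intermediate
5 | (8-hydroxyoctyl)triphenylphosphonium bromide | OCCCCCCCC[P+](c1ccccc1)(c1ccccc1)c1ccccc1.[Br-] | intermediate
6 | sodium 8-(triphenyl-λ5-phosphanylidene)octan-1-olate (alkoxide ylide, formed in the flask) | [Na+].[O-]CCCCCCCC=P(c1ccccc1)(c1ccccc1)c1ccccc1 | intermediate
7 | sodium (Z)-9-[2-(benzyloxy)phenyl]non-8-en-1-olate (formed in the flask) | [Na+].[O-]CCCCCCC/C=C\c1ccccc1OCc1ccccc1 | intermediate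
8 | (Z)-9-[2-(benzyloxy)phenyl]non-8-en-1-ol | OCCCCCCC/C=C\c1ccccc1OCc1ccccc1 | intermediate
9 | (Z)-9-[2-(benzyloxy)phenyl]non-8-enal | O=CCCCCCC/C=C\c1ccccc1OCc1ccccc1 | intermediate
10 | 2,4,6-trihydroxyacetophenone | CC(=O)c1c(O)cc(O)cc1O | starting material
11 | 1-[2,4,6-tris(benzyloxy)phenyl]ethan-1-one | CC(=O)c1c(OCc2ccccc2)cc(OCc2ccccc2)cc1OCc1ccccc1 | intermediate
12 | lithium 1-[2,4,6-tris(benzyloxy)phenyl]ethen-1-olate (formed in the flask) | [Li+].C=C([O-])c1c(OCc2ccccc2)cc(OCc2ccccc2)cc1OCc1ccccc1 | intermediate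
13 | lithium (10Z)-11-[2-(benzyloxy)phenyl]-1-oxo-1-[2,4,6-tris(benzyloxy)phenyl]undec-10-en-3-olate, racemic (formed in the flask) | [Li+].[O-]C(CC(=O)c1c(OCc2ccccc2)cc(OCc2ccccc2)cc1OCc1ccccc1)CCCCCC/C=C\c1ccccc1OCc1ccccc1 | intermediate
14 | (10Z)-11-[2-(benzyloxy)phenyl]-3-hydroxy-1-[2,4,6-tris(benzyloxy)phenyl]undec-10-en-1-one, racemic at C3 | OC(CC(=O)c1c(OCc2ccccc2)cc(OCc2ccccc2)cc1OCc1ccccc1)CCCCCC/C=C\c1ccccc1OCc1ccccc1 | intermediate
15 | (10Z)-11-[2-(benzyloxy)phenyl]-1-oxo-1-[2,4,6-tris(benzyloxy)phenyl]undec-10-en-3-yl acetate, racemic at C3 | CC(=O)OC(CC(=O)c1c(OCc2ccccc2)cc(OCc2ccccc2)cc1OCc1ccccc1)CCCCCC/C=C\c1ccccc1OCc1ccccc1 | intermediate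
16 | (2E,10Z)-11-[2-(benzyloxy)phenyl]-1-[2,4,6-tris(benzyloxy)phenyl]undeca-2,10-dien-1-one | O=C(/C=C/CCCCCC/C=C\c1ccccc1OCc1ccccc1)c1c(OCc2ccccc2)cc(OCc2ccccc2)cc1OCc1ccccc1 | intermediate
17 | 11-(2-hydroxyphenyl)-1-(2,4,6-trihydroxyphenyl)undecan-1-one (achiral) | O=C(CCCCCCCCCCc1ccccc1O)c1c(O)cc(O)cc1O | target

**Total step count:** 10
**Longest linear sequence:** 8 steps (3 → 4 → 5 → 8 → 9 → 14 → 15 → 16 → 17; steps 2, 3, 4, 5, 7, 8, 9, 10)

**Three steps most likely to fail**

Step 7 (directed aldol). The risks are proton transfer from the enolisable aldehyde 9 to the enolate, which gives self-aldol of 9 and recovered 11, and retro-aldol on warming. The fallback sets out from 11, uses 9, and comes back at 14. It replaces the basic enolate by a neutral, isolated nucleophile. Ketone 11 is treated with TMSOTf/Et3N (CH2Cl2, 0 °C) to give the silyl enol ether trimethyl({1-[2,4,6-tris(benzyloxy)phenyl]ethenyl}oxy)silane F1. F1 is combined with 9 in a Lewis-acid-catalysed Mukaiyama aldol addition (Sc(OTf)3, 5 mol %, CH2Cl2, −78 °C). This gives the O-silylated aldol (10Z)-11-[2-(benzyloxy)phenyl]-1-[2,4,6-tris(benzyloxy)phenyl]-3-[(trimethylsilyl)oxy]undec-10-en-1-one F2. Brief treatment with 1 M HCl/THF at 0 °C frees the hydroxyl and gives 14.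

Step 10 (global hydrogenation). If an ortho benzyl ether falls before the enone C=C is saturated, the free phenol can add to the enone to form a 2-alkylchroman-4-one. Long exposure could also start to reduce the aryl ketone. The fallback sets out from 16 and comes back at 17, and it separates the two tasks. The two C=C bonds are hydrogenated first over Pd/C poisoned with 2,2′-bipyridyl (H2 1 atm, MeOH/THF), conditions under which aryl benzyl ethers are kept. This gives 11-[2-(benzyloxy)phenyl]-1-[2,4,6-tris(benzyloxy)phenyl]undecan-1-one F3. The four benzyl groups are then removed non-reductively with BCl3 and pentamethylbenzene as cation scavenger (CH2Cl2, −78 °C), giving 17 with the ketone never exposed to hydrogen as a free phenol.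

Step 6 (tri-O-benzylation). The polyphenoxide of a phloroglucinol is an ambident nucleophile, so ring C-benzylation can eat into the yield. The fallback sets out from 10 and comes back at 11. The first two ethers are made without any phenoxide by a Mitsunobu etherification (BnOH 2.1 equiv, PPh3, DIAD, THF, 0 °C → rt), which is strictly O-selective and spares one chelated ortho hydroxyl. This gives 1-[2,4-bis(benzyloxy)-6-hydroxyphenyl]ethan-1-one F4. The remaining phenol belongs to a ring that is no longer a polyphenoxide and is far less prone to C-alkylation, so it is benzylated with BnBr/K2CO3 in DMF at 80 °C to give 11.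

**Further compounds**
F1 | step 7 | trimethyl({1-[2,4,6-tris(benzyloxy)phenyl]ethenyl}oxy)silane | C=C(O[Si](C)(C)C)c1c(OCc2ccccc2)cc(OCc2ccccc2)cc1OCc1ccccc1
F2 | step 7 | (10Z)-11-[2-(benzyloxy)phenyl]-1-[2,4,6-tris(benzyloxy)phenyl]-3-[(trimethylsilyl)oxy]undec-10-en-1-one, racemic at C3 | C[Si](C)(C)OC(CC(=O)c1c(OCc2ccccc2)cc(OCc2ccccc2)cc1OCc1ccccc1)CCCCCC/C=C\c1ccccc1OCc1ccccc1
F3 | step 10 | 11-[2-(benzyloxy)phenyl]-1-[2,4,6-tris(benzyloxy)phenyl]undecan-1-one | O=C(CCCCCCCCCCc1ccccc1OCc1ccccc1)c1c(OCc2ccccc2)cc(OCc2ccccc2)cc1OCc1ccccc1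
F4 | step 6 | 1-[2,4-bis(benzyloxy)-6-hydroxyphenyl]ethan-1-one | CC(=O)c1c(O)cc(OCc2ccccc2)cc1OCc1ccccc1
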